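**Retrosynthetic overview**

1. Numbering: five-membered ring C1(OAc)–C2–C3(OH, i-Pr)–C4(H)–C10(Me); seven-membered ring C4–C5(O-aroyl)–C6–C7(Me)=C8–C9–C10; β is the face of the C10 methyl, α the opposite face.
2. The strategy rests on C6: it is α to the oxygenated carbon C5 and bonded to the alkene carbon C7. With C5 as a ketone, C6–C7 is the bond between a methyl ketone enolate (acetyl on C4) and a Z vinyl bromide (C7, on a C9–C8 arm at C10).
3. Disconnections, late to early: C5 and C1 esters; C5–H (reduction directed by the C3 hydroxyl); C6–C7 (palladium enolate alkenylation); C1–H (directed reduction); C3–i-Pr (organocerium addition); C10–C9 (enolate alkylation); C4–C5 (vinyl cuprate addition).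
4. Ring order: the cyclopentane comes intact from (R)-4-silyloxycyclopentenone and carries C1, C3, C4 and C10 before the cycloheptene is closed second. C1 is set α before the closure, so no late inversion is needed.

Key step: step 16

Remark: enone 5 and acid 23 are assumed to be commercially available; the C3 silyloxy group of 5 serves only to control C4 and is later oxidised.

**Step 1**
Reactants: 1 ethyl but-2-ynoate
Product: 2 ethyl (2Z)-3-bromobut-2-enoate
Conditions: LiBr, AcOH, MeCN, reflux
Reagents that add atoms: lithium bromide, [Li+].[Br-]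
Why: Hydrobromination of the ynoate (bromide conjugate addition, then protonation anti to bromide) should give the Z β-bromo enoate, with Br cis to the carbon that becomes C9.

**Step 2**
Reactants: 2 ethyl (2Z)-3-bromobut-2-enoate
Product: 3 (2Z)-3-bromobut-2-en-1-ol
Conditions: i-Bu2AlH (2.2 equiv), CH2Cl2, −78 °C to 0 °C
Reagents that add atoms: none
Why: 1,2-Reduction of the ester by the aluminium hydride leaves the vinyl bromide and its geometry untouched.

**Step 3**
Reactants: 3 (2Z)-3-bromobut-2-en-1-ol
Product: 4 (2Z)-1,3-dibromobut-2-ene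
Conditions: CBr4, PPh3, CH2Cl2, 0 °C
Reagents that add atoms: carbon tetrabromide, BrC(Br)(Br)Br
Why: Appel bromination proceeds by SN2 at the primary allylic carbinol, so the alkene geometry is kept.

**Step 4**
Reactants: 5 (4R)-4-[(tert-butyldimethylsilyl)oxy]cyclopent-2-en-1-one
Product: 6 (4R)-4-[(tert-butyldimethylsilyl)oxy]-2-iodocyclopent-2-en-1-one
Conditions: I2, pyridine, CH2Cl2, 0 °C to rt
Reagents that add atoms: iodine, II
Why: α-Iodination of the enone through pyridine conjugate addition, iodination of the enolate and elimination (Baylis–Hillman-type sequence) is standard for cyclic enones.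

**Step 5**
Reactants: 6 (4R)-4-[(tert-butyldimethylsilyl)oxy]-2-iodocyclopent-2-en-1-one
Product: 7 (4R)-4-[(tert-butyldimethylsilyl)oxy]-2-methylcyclopent-2-en-1-one
Conditions: Me4Sn, Pd2(dba)3 (cat.), AsPh3, CuI (cat.), NMP, 60 °C
Reagents that add atoms: tetramethylstannane, C[Sn](C)(C)C
Why: Stille coupling of the α-iodoenone under neutral conditions installs the C10 methyl without disturbing the γ-silyloxy group.

**Step 6**
Reactants: 7 (4R)-4-[(tert-butyldimethylsilyl)oxy]-2-methylcyclopent-2-en-1-one
Product: 8 tert-butyl{[(1R,2R)-2-ethenyl-3-methyl-4-(trimethylsilyloxy)cyclopent-3-en-1-yl]oxy}dimethylsilane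
Conditions: CH2=CHMgBr, CuBr·SMe2 (10 mol %), Me3SiCl, HMPA, THF, −78 °C; then Et3N
Reagents that add atoms: vinylmagnesium bromide, C=C[Mg]Br; chlorotrimethylsilane, C[Si](C)(C)Cl
Why: Copper-catalysed, silyl-chloride-accelerated conjugate addition should deliver the vinyl group anti to the C3 silyloxy group, as in prostaglandin three-component couplings, which sets C4 (β-vinyl) and traps the C1/C10 enolate regiospecifically.

**Step 7**
Reactants: 8 trimethylsilyl enol ether; 4 (2Z)-1,3-dibromobut-2-ene
Product: 10 (2R,3R,4R)-2-[(2Z)-3-bromobut-2-en-1-yl]-4-[(tert-butyldimethylsilyl)oxy]-3-ethenyl-2-methylcyclopentan-1-one, via lithium enolate 9 (not isolated)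
Conditions: MeLi (1.0 equiv), THF, 0 °C; then 4, HMPA, −78 °C to −20 °C
Reagents that add atoms: none
Why: MeLi cleaves the Si–O bond to release the regiodefined lithium enolate, which is C-alkylated (SN2) by the allylic bromide of 4 anti to the adjacent C4 vinyl group, setting the C10 quaternary centre (methyl β, arm α); the vinylic bromide is inert to SN2.

**Step 8**
Reactants: 10 ketone
Product: 11 ethylene ketal of 10 at C1 (3α-OTBS, 4β-vinyl, 10β-Me, 10α-arm)
Conditions: (Me3SiOCH2)2, Me3SiOTf (cat.), CH2Cl2, −78 °C to −20 °C
Reagents that add atoms: 1,2-bis(trimethylsilyloxy)ethane, C[Si](C)(C)OCCO[Si](C)(C)C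
Why: Aprotic silyl-triflate-catalysed ketalisation masks the C1 ketone without the protic acid that would eliminate the β-silyloxy group, so that C3 can become a ketone without forming a 1,3-diketone.

**Step 9**
Reactants: 11 ketal silyl ether
Product: 12 C3 alcohol (3α-OH) of the ketal
Conditions: Bu4NF, THF, 0 °C to rt
Reagents that add atoms: none
Why: Fluoride cleaves the secondary silyl ether; the ketal, both alkenes and the vinyl bromide are inert.

**Step 10**
Reactants: 12 C3 alcohol
Product: 13 C3 ketone (C1 dioxolane, 4β-vinyl)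
Conditions: Dess–Martin periodinane, NaHCO3, CH2Cl2, 0 °C
Reagents that add atoms: none
Why: Buffered Dess–Martin oxidation is non-enolising; the β,γ-unsaturated ketone should be used crude to avoid alkene migration or epimerisation at C4.

**Step 11**
Reactants: 13 C3 ketone
Product: 14 tertiary alcohol (3β-OH, 3α-isopropyl; C1 dioxolane)
Conditions: i-PrMgCl, CeCl3, THF, −78 °C
Reagents that add atoms: isopropylmagnesium chloride, CC(C)[Mg]Cl
Why: Organocerium 1,2-addition, chosen for its low basicity toward the enolisable ketone, should occur on the α face, anti to the adjacent 4β-vinyl group (the C1 ketal is face-neutral), which sets C3.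

**Step 12**
Reactants: 14 tertiary alcohol ketal
Product: 15 β-hydroxy ketone (C1 ketone, 3β-OH)
Conditions: PPTS, acetone/H2O, 45 °C
Reagents that add atoms: water, O
Why: Mild acid-catalysed ketal hydrolysis regenerates the C1 ketone; a weak acid is used so that the tertiary β-hydroxyl is not eliminated.

**Step 13**
Reactants: 15 β-hydroxy ketone
Product: 16 diol (1α-OH, 3β-OH)
Conditions: Me4NBH(OAc)3, MeCN/AcOH, −30 °C to 0 °C
Reagents that add atoms: none
Why: Evans–Saksena reduction: the 3β-hydroxyl binds boron and delivers hydride intramolecularly to the β face of C1, giving the trans-1,3-diol and setting C1 (α-OH); ketones without a directing hydroxyl are not reduced by this reagent.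

**Step 14**
Reactants: 16 diol
Product: 17 bis(triethylsilyl) ether
Conditions: Et3SiOTf (3 equiv), 2,6-lutidine, CH2Cl2, −78 °C to rt
Reagents that add atoms: triethylsilyl trifluoromethanesulfonate, CC[Si](CC)(CC)OS(=O)(=O)C(F)(F)F
Why: Silyl triflate silylation caps the hindered secondary and the tertiary alcohol, so that no alkoxide (retro-aldol at C3) can form in the basic key step.

**Step 15**
Reactants: 17 bis(triethylsilyl) ether
Product: 18 methyl ketone (4β-acetyl, 1α-OTES, 3β-OTES, 10α-(Z)-3-bromobut-2-enyl)
Conditions: PdCl2 (cat.), CuCl, O2 (1 atm), DMF/H2O, rt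
Reagents that add atoms: water, O (carbonyl oxygen; dioxygen, O=O, is the terminal oxidant)
Why: Tsuji–Wacker oxidation: Markovnikov hydroxypalladation of the monosubstituted alkene gives the methyl ketone (C5, C6); the trisubstituted bromoalkene is too hindered and electron-poor to react.

**Step 16**
Reactants: 18 methyl ketone
Product: 19 trans-fused bicyclic C5 ketone with the C7=C8 alkene (1α-OTES, 3β-OTES)
Conditions: Pd(PPh3)4 (20 mol %), KOtBu (2.5 equiv), THF (0.01 M), rt to 45 °C; then NH4Cl (aq), 0 °C
Reagents that add atoms: none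
Why: Oxidative addition of zerovalent palladium into the C7–Br bond gives a Z alkenylpalladium bromide; KOtBu removes a C6 methyl proton, the enolate displaces bromide on palladium to give an eight-membered C,C-palladacycle, and reductive elimination forms C6–C7. The closest known reaction is the intramolecular palladium-catalysed α-alkenylation of ketones with vinyl halides under Pd(PPh3)4/KOtBu, well established for five- and six-membered rings and applied here to a seven-membered ring. The cycloheptene closes in a 7-(enolendo) mode with the alkene kept at C7=C8 inside the ring, which is possible only because the bromide is Z (Br cis to C9). No stereocentre is formed; the trans ring fusion follows from the trans acetyl and arm on C4 and C10. The step needs enolisation at the methyl group and not at C4: C4–H is a methine between two fully substituted carbons, its enolate would be a strained tetrasubstituted one, and the C3 oxygen is silylated so that retro-aldol cleavage cannot start. The product is more acidic at C6 (α to the ketone and allylic) and should rest as its dienolate, which protects C4 from epimerisation and returns the β,γ-unsaturated ketone on kinetic α-protonation.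

**Step 17**
Reactants: 19 bicyclic ketone
Product: 20 keto diol (1α-OH, 3β-OH, C5 ketone)
Conditions: HF·pyridine, pyridine, THF, 0 °C to rt
Reagents that add atoms: none
Why: Buffered fluoride cleaves both triethylsilyl ethers without the basic conditions that could cause retro-aldol cleavage or alkene migration.

**Step 18**
Reactants: 20 keto diol
Product: 21 C1 acetate (3β-OH, C5 ketone)
Conditions: Ac2O, pyridine, DMAP (cat.), CH2Cl2, 0 °C
Reagents that add atoms: acetic anhydride, CC(=O)OC(C)=O
Why: Acylation under nucleophilic catalysis discriminates the secondary C1 hydroxyl from the tertiary C3 hydroxyl.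

**Step 19**
Reactants: 21 keto acetate
Product: 22 5α-alcohol (1α-OAc, 3β-OH)
Conditions: Me4NBH(OAc)3, MeCN/AcOH, −20 °C
Reagents that add atoms: none
Why: Evans–Saksena reduction directed by the 3β-hydroxyl: the O3–C3–C4–C5 torsion of the six-membered transition state is fixed by the trans ring fusion, so hydride should reach C5 from the β face (the side of C3), giving the 5α-alcohol with H-5 anti to H-4 and setting C5.

**Step 20**
Reactants: 22 5α-alcohol; 23 4-[(tert-butyldimethylsilyl)oxy]benzoic acid
Product: 24 5-O-(4-silyloxybenzoyl) ester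
Conditions: DCC, DMAP, CH2Cl2, rt
Reagents that add atoms: none
Why: Steglich esterification acylates the only free secondary hydroxyl; the tertiary C3 hydroxyl does not react under these conditions.

**Step 21**
Reactants: 24 silyl-protected diester
Product: 25 CNP0275279.1
Conditions: Bu4NF, AcOH, THF, 0 °C
Reagents that add atoms: none
Why: Buffered fluoride cleaves the aryl silyl ether far faster than it touches the two esters, releasing the phenol.

**Compound list**

1 | ethyl but-2-ynoate | CC#CC(=O)OCC | starting material
2 | ethyl (2Z)-3-bromobut-2-enoate | CCOC(=O)/C=C(/C)Br | intermediate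
3 | (2Z)-3-bromobut-2-en-1-ol | OC/C=C(/C)Br | intermediate
4 | (2Z)-1,3-dibromobut-2-ene | BrC/C=C(/C)Br | intermediate
5 | (4R)-4-[(tert-butyldimethylsilyl)oxy]cyclopent-2-en-1-one | O=C1C=C[C@H](O[Si](C)(C)C(C)(C)C)C1 | starting material
6 | (4R)-4-[(tert-butyldimethylsilyl)oxy]-2-iodocyclopent-2-en-1-one | O=C1C(I)=C[C@H](O[Si](C)(C)C(C)(C)C)C1 | intermediate
7 | (4R)-4-[(tert-butyldimethylsilyl)oxy]-2-methylcyclopent-2-en-1-one | O=C1C(C)=C[C@H](O[Si](C)(C)C(C)(C)C)C1 | intermediate
8 | tert-butyl{[(1R,2R)-2-ethenyl-3-methyl-4-(trimethylsilyloxy)cyclopent-3-en-1-yl]oxy}dimethylsilane (vinyl trans to OTBS) | CC1=C(O[Si](C)(C)C)C[C@@H](O[Si](C)(C)C(C)(C)C)[C@@H]1C=C | intermediate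
9 | lithium (3R,4R)-4-[(tert-butyldimethylsilyl)oxy]-3-ethenyl-2-methylcyclopent-1-en-1-olate | CC1=C([O-])C[C@@H](O[Si](C)(C)C(C)(C)C)[C@@H]1C=C.[Li+] | intermediate (not isolated)
10 | (2R,3R,4R)-2-[(2Z)-3-bromobut-2-en-1-yl]-4-[(tert-butyldimethylsilyl)oxy]-3-ethenyl-2-methylcyclopentan-1-one | O=C1C[C@@H](O[Si](C)(C)C(C)(C)C)[C@H](C=C)[C@@]1(C)C/C=C(/C)Br | intermediate
11 | ethylene ketal of 10 at C1 (3α-OTBS, 4β-vinyl, 10β-methyl, 10α-(Z)-3-bromobut-2-enyl) | C1COC2(O1)C[C@@H](O[Si](C)(C)C(C)(C)C)[C@H](C=C)[C@@]2(C)C/C=C(/C)Br | intermediate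
12 | C3 alcohol of the ketal (3α-OH) | C1COC2(O1)C[C@@H](O)[C@H](C=C)[C@@]2(C)C/C=C(/C)Br | intermediate
13 | C3 ketone of the ketal (4β-vinyl) | C1COC2(O1)CC(=O)[C@H](C=C)[C@@]2(C)C/C=C(/C)Br | intermediate
14 | tertiary alcohol (3β-OH, 3α-isopropyl, C1 dioxolane) | C1COC2(O1)C[C@@](O)(C(C)C)[C@H](C=C)[C@@]2(C)C/C=C(/C)Br | intermediate
15 | β-hydroxy ketone (C1 ketone, 3β-OH, 3α-isopropyl, 4β-vinyl) | O=C1C[C@@](O)(C(C)C)[C@H](C=C)[C@@]1(C)C/C=C(/C)Br | intermediate
16 | diol (1α-OH, 3β-OH) | O[C@H]1C[C@@](O)(C(C)C)[C@H](C=C)[C@@]1(C)C/C=C(/C)Br | intermediate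
17 | 1α,3β-bis(triethylsilyl) ether (4β-vinyl) | CC[Si](CC)(CC)O[C@H]1C[C@@](O[Si](CC)(CC)CC)(C(C)C)[C@H](C=C)[C@@]1(C)C/C=C(/C)Br | intermediate
18 | cyclopentyl methyl ketone (4β-acetyl, 1α-OTES, 3β-OTES, 10α-(Z)-3-bromobut-2-enyl) | CC[Si](CC)(CC)O[C@H]1C[C@@](O[Si](CC)(CC)CC)(C(C)C)[C@H](C(C)=O)[C@@]1(C)C/C=C(/C)Br | intermediate
19 | trans-fused bicyclic C5 ketone with C7=C8 alkene (1α-OTES, 3β-OTES) | CC[Si](CC)(CC)O[C@H]1C[C@@](O[Si](CC)(CC)CC)(C(C)C)[C@@H]2C(=O)CC(C)=CC[C@@]12C | intermediate
20 | keto diol (1α-OH, 3β-OH, C5 ketone) | O[C@H]1C[C@@](O)(C(C)C)[C@@H]2C(=O)CC(C)=CC[C@@]12C | intermediate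
21 | 1α-acetate of 20 | CC(=O)O[C@H]1C[C@@](O)(C(C)C)[C@@H]2C(=O)CC(C)=CC[C@@]12C | intermediate
22 | 5α-alcohol (1α-OAc, 3β-OH) | CC(=O)O[C@H]1C[C@@](O)(C(C)C)[C@@H]2[C@@H](O)CC(C)=CC[C@@]12C | intermediate
23 | 4-[(tert-butyldimethylsilyl)oxy]benzoic acid | CC(C)(C)[Si](C)(C)Oc1ccc(cc1)C(=O)O | starting material
24 | 5-O-[4-(tert-butyldimethylsilyloxy)benzoyl] ester of 22 | CC(=O)O[C@H]1C[C@@](O)(C(C)C)[C@@H]2[C@@H](OC(=O)c3ccc(O[Si](C)(C)C(C)(C)C)cc3)CC(C)=CC[C@@]12C | intermediate
25 | CNP0275279.1 | CC(=O)O[C@H]1C[C@@](O)(C(C)C)[C@@H]2[C@@H](OC(=O)c3ccc(O)cc3)CC(C)=CC[C@@]12C | target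

**Step count and risks**

Total step count: 21. Longest linear sequence: 18 steps (steps 4 to 21, from 5); steps 1 to 3 make the alkylating agent 4.

Steps most likely to fail:

1. Step 16. The alkoxide base may remove HBr from the Z vinyl bromide (H-8 is anti to Br) to give the butynyl arm, the alkenylpalladium may be protonated, or the eight-membered palladacycle may close too slowly. Fallback: setting out from 18, kinetic deprotonation at the methyl group and silylation (LiN(i-Pr)2, Me3SiCl, THF, −78 °C) would give the terminal trimethylsilyl enol ether F1. A fluoride-promoted palladium coupling through the tributyltin enolate (Pd2(dba)3, P(t-Bu)3, Bu3SnF, CsF, toluene, 80 °C) would then form C6–C7 with the enolate regiochemistry fixed beforehand and no alkoxide present. It comes back to the route at 19.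

2. Step 7. Proton transfer from the product (C2–H) to unreacted enolate, followed by β-elimination of the silyloxy group, may consume the enolate, and O-alkylation may compete. Fallback: setting out from 8, the alkylation is run with an extra equivalent of LiN(SiMe3)2 and finished with DBU, so that the alkylated ketone is deliberately taken on to the cyclopent-2-enone F2 by loss of the silanol. Nucleophilic epoxidation (H2O2, NaOH, MeOH, 0 °C), anti to the C4 vinyl group, would give the α-epoxy ketone F3. Reductive opening at C2 (PhSeSePh, NaBH4, EtOH, AcOH) would give the 3α-hydroxy ketone F4. Silylation (t-BuMe2SiCl, imidazole, DMF) comes back to the route at 10. The C3 oxygen is thus put back after the quaternary centre is in place.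

3. Step 11. The organometallic may enolise the β,γ-unsaturated ketone (alkene migration, epimerisation at C4) or transfer a β-hydride (reduction in place of addition). Fallback: setting out from 13, a samarium Barbier reaction (2-iodopropane, SmI2, HMPA, THF, rt) generates the isopropyl nucleophile by single-electron reduction in the presence of the ketone, without a preformed basic organometallic. It comes back to the route at 14 and makes no new compound.

**Further compounds**

F1 | step 16 | trimethylsilyl enol ether of 18 (C5–OSiMe3, C5=C6H2) | CC[Si](CC)(CC)O[C@H]1C[C@@](O[Si](CC)(CC)CC)(C(C)C)[C@H](C(=C)O[Si](C)(C)C)[C@@]1(C)C/C=C(/C)Br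
F2 | step 7 | cyclopent-2-enone (C1 ketone, C2=C3, 4β-vinyl, 10β-methyl, 10α-(Z)-3-bromobut-2-enyl) | O=C1C=C[C@H](C=C)[C@@]1(C)C/C=C(/C)Br
F3 | step 7 | 2α,3α-epoxy ketone of F2 | O=C1[C@H]2O[C@H]2[C@H](C=C)[C@@]1(C)C/C=C(/C)Br
F4 | step 7 | 3α-hydroxy ketone (desilylated 10) | O=C1C[C@@H](O)[C@H](C=C)[C@@]1(C)C/C=C(/C)Br
F0 | step 11 | none | none
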